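**Retrosynthetic overview**
1. 14 ⇐ 12: one HF treatment opens a 2-(silylmethyl)oxolane by Peterson-type elimination (frees the 11β-OH and C16=C17) and removes the acetonide and MOM ester.
2. 12 ⇐ 9: the C11–O bond is made by visible-light hypoiodite 1,5-hydrogen transfer from an endo 16-alkoxy radical (key step); 9 ⇐ norketone 7 + Me3SiCH2MgCl (8).
3. 7 ⇐ 4: the ring A 2β,3β-diol comes from dehydration of the 3β-OH, OsO4 on the convex β face, then acetonide protection.
4. 4 ⇐ GA4 (1): MOM ester, then ozonolysis of C16=C17 (C17 is returned later from 8).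
5. Ring order: rings A–D and the lactone are bought in 1; the only ring formed is the temporary C11–O–C16 oxolane (step 7), opened again in step 8.

Target: CNP0322347.1 is 2β,3β,11β-trihydroxy-GA9 (11β-hydroxy-GA34), where GA9 is the hydroxyl-free parent with the 19,10-lactone, the 7-oic acid and exocyclic C16=C17. The 2β/3β-diol is cis. The 11β-OH is axial on ring C, on the face of the C15–C16 bridge.

Assumption: GA4, the 3β-hydroxy gibberellin plant hormone made by fermentation and sold as a plant-growth regulator, is taken as the commercial chiral starting material. C4, C5, C6, C8, C9, C10 and C13 come from it; C2/C3 (step 4) and C11 (step 7) are set under control of its framework.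

**Step 1**
Reactants: 1 GA4
Product: 2 GA4 methoxymethyl (MOM) ester
Conditions: MOMCl, iPr2NEt, CH2Cl2, 0 °C
Reagents that add atoms: chloromethyl methyl ether, COCCl
Why: carboxylate O-alkylation (bimolecular substitution on the α-chloro ether) is far faster than etherification of the hindered axial 3β-OH at 0 °C, and no stereocenter is touched.

**Step 2**
Reactants: 2 GA4 methoxymethyl ester
Product: 4 17-nor-16-oxo-GA4 MOM ester, via secondary ozonide 3 (not isolated)
Conditions: O3, CH2Cl2, −78 °C; then Me2S, −78 °C to rt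
Reagents that add atoms: ozone, [O-][O+]=O
Why: Criegee ozonolysis of the only C=C gives the ring D ketone after reductive cleavage of ozonide 3; the flanking centers C13 and C8 are bridgeheads and cannot epimerise.

**Step 3**
Reactants: 4 17-nor-16-oxo-GA4 MOM ester
Product: 5 17-nor-16-oxo-2,3-didehydro-GA9 MOM ester
Conditions: Martin sulfurane Ph2S[OC(CF3)2Ph]2, CH2Cl2, 0 °C to rt
Reagents that add atoms: none
Why: Martin sulfurane dehydration (anti elimination through the alkoxysulfonium) with the axial 3β-oxygen anti-periplanar to the axial 2α-H; C4 is quaternary so only the C2=C3 alkene can form, and the C3 center erased here is re-set in step 4.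

**Step 4**
Reactants: 5 17-nor-16-oxo-2,3-didehydro-GA9 MOM ester
Product: 6 2β,3β-dihydroxy-17-nor-16-oxo-GA9 MOM ester
Conditions: OsO4 (5 mol %), NMO, acetone–H2O 4:1, rt
Reagents that add atoms: osmium tetroxide (catalytic oxygen carrier), O=[Os](=O)(=O)=O; N-methylmorpholine N-oxide, C[N+]1([O-])CCOCC1; water, O
Why: Upjohn syn-dihydroxylation; OsO4 adds suprafacially to the convex β face because the α face of ring A is covered by the 19,10-lactone bridge, which sets C2 and C3 together as the cis 2β,3β-diol.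

**Step 5**
Reactants: 6 2β,3β-dihydroxy-17-nor-16-oxo-GA9 MOM ester
Product: 7 2β,3β-O-isopropylidene-17-nor-16-oxo-GA9 MOM ester
Conditions: 2-methoxypropene, PPTS (cat.), CH2Cl2, 0 °C
Reagents that add atoms: 2-methoxypropene, COC(C)=C
Why: acid-catalysed acetonide formation on the cis (axial/equatorial) diol protects it from glycol cleavage and alkoxy-radical chemistry in step 7, without change at any stereocenter.

**Step 6**
Reactants: 7 2β,3β-O-isopropylidene-17-nor-16-oxo-GA9 MOM ester; 8 (trimethylsilyl)methylmagnesium chloride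
Product: 9 tertiary β-hydroxysilane (16-endo-hydroxy-17-trimethylsilyl-16,17-dihydro compound)
Conditions: CeCl3, THF, −78 °C; aq NH4Cl
Reagents that add atoms: (trimethylsilyl)methylmagnesium chloride, C[Si](C)(C)C[Mg]Cl
Why: organocerium 1,2-addition (first half of a Peterson olefination) is selective for the ketone over lactone and ester at −78 °C; the nucleophile enters from the open exo face (C14 side) because the endo face is blocked by the axial 11β-H, so the new 16-OH is endo and points at C11.

**Step 7**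
Reactants: 9 tertiary β-hydroxysilane
Product: 12 11β,16-epoxy-17-trimethylsilyl oxolane (β-silyl ether), via hypoiodite 10 (not isolated), via 11α-iodo alcohol 11 (not isolated)
Conditions: PhI(OAc)2, I2, cyclohexane–CH2Cl2, hν (visible, tungsten lamp), 0–10 °C
Reagents that add atoms: none
Why: Proposed new method: hypoiodite δ-C–H etherification run on a Peterson β-hydroxysilane, a substrate class on which it has not been shown; AcOI turns the only free OH into hypoiodite 10, visible light cleaves O–I, and the endo 16-alkoxy radical, held about 2 Å from the axial 11β-H across the bicyclo[3.2.1]octane, abstracts it through a six-membered transition state faster than β-scission can expel Me3SiCH2• or open ring D (cold, non-polar medium chosen for this); the C11 radical is iodinated from the open α face to 11, and the iodide, activated by the hypervalent-iodine oxidant, is displaced with inversion by the 16-OH, so the new C11–O bond can only lie on the β face; closest known reaction type: Suárez PhI(OAc)2/I2 hypoiodite 1,5-hydrogen-transfer etherification of rigid tertiary alcohols (cedrol type), extended here so the oxolane keeps a β-silicon for Peterson-type opening.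

**Step 8**
Reactants: 12 11β,16-epoxy-17-trimethylsilyl oxolane (β-silyl ether)
Product: 14 2β,3β,11β-trihydroxy-GA9 (target), via alkenol acetonide MOM ester 13 (not isolated)
Conditions: 48% aq HF, MeCN, 0 °C to rt
Reagents that add atoms: none
Why: acid Peterson-type anti-elimination on a β-silyl tertiary ether (O-protonation, ionisation at C16 assisted by the anti-periplanar C–Si bond, fluoride attack on silicon) gives only the exocyclic C16=C17 alkene and frees the 11β-OH without breaking the C11–O bond; the same dilute HF hydrolyses the acetonide and the MOM ester, and it is too weak an acid to protonate the 1,1-disubstituted alkene, so the 11β-OH does not add back.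

**Compound list**
1 | GA4 (3β-hydroxy-GA9), the 3β-hydroxy gibberellin plant hormone: 19,10-lactone on the α face, 3β-OH (axial), 6β-CO2H, exocyclic C16=C17, no 13-OH | C=C1C[C@]23C[C@H]1CC[C@H]2[C@@]12CC[C@H](O)[C@@](C)(C(=O)O1)[C@H]2[C@@H]3C(=O)O | starting material
2 | GA4 methoxymethyl ester (7-CO2CH2OCH3) | C=C1C[C@]23C[C@H]1CC[C@H]2[C@@]12CC[C@H](O)[C@@](C)(C(=O)O1)[C@H]2[C@@H]3C(=O)OCOC | intermediate
3 | secondary ozonide of 2 (spiro-1,2,4-trioxolane on C16, both C16 epimers) | C7OOC1(O7)C[C@]23C[C@H]1CC[C@H]2[C@@]12CC[C@H](O)[C@@](C)(C(=O)O1)[C@H]2[C@@H]3C(=O)OCOC | intermediate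
4 | 17-nor-16-oxo-GA4 MOM ester (ring D ketone, 3β-OH) | O=C1C[C@]23C[C@H]1CC[C@H]2[C@@]12CC[C@H](O)[C@@](C)(C(=O)O1)[C@H]2[C@@H]3C(=O)OCOC | intermediate
5 | 17-nor-16-oxo-2,3-didehydro-GA9 MOM ester (C2=C3 alkene, C16 ketone) | O=C1C[C@]23C[C@H]1CC[C@H]2[C@@]12CC=C[C@@](C)(C(=O)O1)[C@H]2[C@@H]3C(=O)OCOC | intermediate
6 | 2β,3β-dihydroxy-17-nor-16-oxo-GA9 MOM ester (cis-diol on the β face) | O=C1C[C@]23C[C@H]1CC[C@H]2[C@@]12C[C@H](O)[C@H](O)[C@@](C)(C(=O)O1)[C@H]2[C@@H]3C(=O)OCOC | intermediate
7 | 2β,3β-O-isopropylidene-17-nor-16-oxo-GA9 MOM ester | O=C1C[C@]23C[C@H]1CC[C@H]2[C@@]12C[C@H](O5)[C@H](OC5(C)C)[C@@](C)(C(=O)O1)[C@H]2[C@@H]3C(=O)OCOC | intermediate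
8 | (trimethylsilyl)methylmagnesium chloride | C[Si](C)(C)C[Mg]Cl | starting material
9 | tertiary β-hydroxysilane: 16-OH endo (facing C11), 16-CH2SiMe3 exo (toward C14), 2β,3β-acetonide, MOM ester | C[Si](C)(C)C[C@]1(O)C[C@]23C[C@H]1CC[C@H]2[C@@]12C[C@H](O5)[C@H](OC5(C)C)[C@@](C)(C(=O)O1)[C@H]2[C@@H]3C(=O)OCOC | intermediate
10 | 16-O-iodo hypoiodite of 9 | C[Si](C)(C)C[C@]1(OI)C[C@]23C[C@H]1CC[C@H]2[C@@]12C[C@H](O5)[C@H](OC5(C)C)[C@@](C)(C(=O)O1)[C@H]2[C@@H]3C(=O)OCOC | intermediate
11 | 11α-iodo derivative of 9 (iodine equatorial on ring C) | C[Si](C)(C)C[C@]1(O)C[C@]23C[C@H]1C[C@@H](I)[C@H]2[C@@]12C[C@H](O5)[C@H](OC5(C)C)[C@@](C)(C(=O)O1)[C@H]2[C@@H]3C(=O)OCOC | intermediate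
12 | 11β,16-epoxy-17-trimethylsilyl-16,17-dihydro compound: oxolane oxygen bridging C11 (β, axial) and C16, CH2SiMe3 exo, acetonide, MOM ester | C[Si](C)(C)C[C@]1(O6)C[C@]23C[C@H]1C[C@H]6[C@H]2[C@@]12C[C@H](O5)[C@H](OC5(C)C)[C@@](C)(C(=O)O1)[C@H]2[C@@H]3C(=O)OCOC | intermediate
13 | 11β-hydroxy-2β,3β-O-isopropylidene-GA9 MOM ester (C16=C17 restored) | C=C1C[C@]23C[C@H]1C[C@H](O)[C@H]2[C@@]12C[C@H](O5)[C@H](OC5(C)C)[C@@](C)(C(=O)O1)[C@H]2[C@@H]3C(=O)OCOC | intermediate
14 | 2β,3β,11β-trihydroxy-GA9 (CNP0322347.1) | C=C1C[C@]23C[C@H]1C[C@H](O)[C@H]2[C@@]12C[C@H](O)[C@H](O)[C@@](C)(C(=O)O1)[C@H]2[C@@H]3C(=O)O | target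

**Totals:** 8 steps; longest linear sequence 8 steps (1 to 14).

**Steps most likely to fail, with fallbacks**

Step 7 (proposed new method). The risk is β-scission of the 16-alkoxy radical (loss of Me3SiCH2• or opening of ring D), hydrogen abstraction from an SiCH3 group instead of from C11, or acid-triggered Peterson elimination of 9 by the acetic acid formed. The fallback uses only known reaction types and swaps silicon for a halide handle. It sets out from ketone 7. Corey–Chaykovsky methylenation (Me3S+ I−, KN(SiMe3)2, THF; exo attack) gives the endo-oxygen spiro-epoxide F1. Li2NiBr4 in THF opens it at the primary carbon to the 17-bromo-16-endo-ol bromohydrin F2. The standard PhI(OAc)2/I2/visible-light hypoiodite reaction then gives the 17-bromo-11β,16-ether F3. Zn/NH4Cl in EtOH (Boord reductive elimination) expels the alkoxide and returns to the route at compound 13, now isolated, which is taken to 14 with the HF conditions of step 8.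

Step 8. The risk is slow acetonide cleavage, with longer acid exposure letting the 11β-OH add back to C16=C17 to give a dead-end 16-methyl ether. The fallback sets out from 12 and masks the alkene/alcohol pair in an acid-inert form. BF3·OEt2 in CH2Cl2 at −78 °C performs only the Peterson-type opening and 13 is isolated. NIS in MeCN at 0 °C (iodoetherification) gives the protected 17-iodo-11β,16-ether F4. Aqueous HCl in THF removes the acetonide and MOM ester to give the iodo-ether triol acid F5. Zn/NH4Cl in EtOH (Boord elimination, near-neutral) then returns to the route at the target 14.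

Step 3. The risk is that the neopentyl, axial 3β-alcohol ionises and rearranges, or that the concave 2α-H is not reached. The fallback avoids the alkene and sets out from 2. Dess–Martin periodinane gives the 3-oxo ester F6. KN(SiMe3)2 followed by racemic 2-(phenylsulfonyl)-3-phenyloxaziridine (Davis hydroxylation of the C2 enolate from the convex β face) gives the 2β-hydroxy-3-ketone F7. KBH(sBu)3 in THF at −78 °C delivers hydride equatorially to give the axial 3β-alcohol, the cis-diol GA34 MOM ester F8. Ozonolysis under step 2 conditions returns to the route at compound 6.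

**Further compounds**
F1 | step 7 | spiro-epoxide at C16 (oxygen endo, CH2 exo), 2β,3β-acetonide, MOM ester | C6[C@]1(O6)C[C@]23C[C@H]1CC[C@H]2[C@@]12C[C@H](O5)[C@H](OC5(C)C)[C@@](C)(C(=O)O1)[C@H]2[C@@H]3C(=O)OCOC
F2 | step 7 | 17-bromo-16-endo-hydroxy-16,17-dihydro bromohydrin, acetonide, MOM ester | BrC[C@]1(O)C[C@]23C[C@H]1CC[C@H]2[C@@]12C[C@H](O5)[C@H](OC5(C)C)[C@@](C)(C(=O)O1)[C@H]2[C@@H]3C(=O)OCOC
F3 | step 7 | 17-bromo-11β,16-epoxy-16,17-dihydro ether, acetonide, MOM ester | BrC[C@]1(O6)C[C@]23C[C@H]1C[C@H]6[C@H]2[C@@]12C[C@H](O5)[C@H](OC5(C)C)[C@@](C)(C(=O)O1)[C@H]2[C@@H]3C(=O)OCOC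
F4 | step 8 | 17-iodo-11β,16-epoxy-16,17-dihydro ether, acetonide, MOM ester | IC[C@]1(O6)C[C@]23C[C@H]1C[C@H]6[C@H]2[C@@]12C[C@H](O5)[C@H](OC5(C)C)[C@@](C)(C(=O)O1)[C@H]2[C@@H]3C(=O)OCOC
F5 | step 8 | 17-iodo-11β,16-epoxy-2β,3β-dihydroxy-16,17-dihydro-GA9 (free 7-acid) | IC[C@]1(O6)C[C@]23C[C@H]1C[C@H]6[C@H]2[C@@]12C[C@H](O)[C@H](O)[C@@](C)(C(=O)O1)[C@H]2[C@@H]3C(=O)O
F6 | step 3 | 3-oxo-GA4 MOM ester (3-ketone, 16-ene) | C=C1C[C@]23C[C@H]1CC[C@H]2[C@@]12CCC(=O)[C@@](C)(C(=O)O1)[C@H]2[C@@H]3C(=O)OCOC
F7 | step 3 | 2β-hydroxy-3-oxo-GA9 MOM ester | C=C1C[C@]23C[C@H]1CC[C@H]2[C@@]12C[C@H](O)C(=O)[C@@](C)(C(=O)O1)[C@H]2[C@@H]3C(=O)OCOC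
F8 | step 3 | GA34 MOM ester (2β,3β-dihydroxy-GA9 MOM ester, 16-ene) | C=C1C[C@]23C[C@H]1CC[C@H]2[C@@]12C[C@H](O)[C@H](O)[C@@](C)(C(=O)O1)[C@H]2[C@@H]3C(=O)OCOC
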